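The readings are simulated with made-up constants; noise was put on by code.

41.7% of the J charged, the mean of Friday's 4 readings of E, is where you can start, since those readings stand level from 0.833 d on. J and E together fall short of the charge, so a third form holds some J; you can count it with J as one pool. Suppose one J and one Z give one E. Then cE divided by the pool and by cZ, where cZ is the Z charged less cE, gives the plateau number, an apparent equilibrium constant: 11.5 L mol⁻¹ as read from Friday's run.

| setting | Thursday's | Friday's | Wednesday's | flask |
|---|---|---|---|---|
| J | 35 mM | 35 mM | 35 mM | 35 mM |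
| Z | 49 mM | 77 mM | 35 mM | 35.0 mM |
| X | 7 mM | 7 mM | 14 mM | 7.00 mM |
| L | 35 mM | 35 mM | 35 mM | 35.0 mM |
| remark | run made earlier | run made earlier | run made earlier |  |
| time |  |  |  | 4.0 d |

| run | time / d | E / % | J / % |
|---|---|---|---|
| Thursday's | 0.250 | 28.2 | 40.7 |
| Thursday's | 0.625 | 30.4 | 39.6 |
| Thursday's | 1.25 | 30.7 | 40.0 |
| Thursday's | 3.00 | 32.7 | 39.5 |
| Friday's | 0.833 | 40.7 | 33.7 |
| Friday's | 1.67 | 42.9 | 35.3 |
| Friday's | 2.50 | 41.6 | 32.4 |
| Friday's | 3.00 | 41.6 | 34.0 |
| Wednesday's | 0.250 | 21.5 | 45.0 |
| Wednesday's | 0.625 | 22.0 | 45.4 |
| Wednesday's | 1.25 | 24.3 | 44.1 |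
| Wednesday's | 3.00 | 22.8 | 43.7 |

(readings scatter by 1 percentage point)

- at 4.0 d, what has stopped the reaction, if anything has (forward and back rates have come level / it is still moving / all of J has reacted / Z has run out first)
- how much E there is at 4.0 d, in percent of the J charged

- the reaction counts as stopped when no species that holds the J changes by six tenths of a point or more over the second half of the time

Now take two extreme versions of this flask, each one quadratic in cE. In the first, X holds no Z at the end, and the plateau number gives 23.5% of E. In the second, each X holds one Z for good. Friday's run, read that way, gives 12.9 L mol⁻¹, and this flask then gives 21.0%.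

Both numbers rest on Friday's scattered readings, so they mark a rough range for this flask, not firm bounds. Wednesday's run tells you where, since it differs from this flask in X. The second version puts it at 16.4%, yet its last readings are 24.3% and 22.8%. So my reckoning is the upper end, 23.5%, with forward and back rates level by 4.0 d, and about 26.8 mM of Z still free.

The forecast says forward and back rates have come level and 26.7%, within 25% to 28.5%, holding that “every run has reached equilibrium well before 3 d”, and its number stands higher than mine.

The flask gives forward and back rates have come level, with 24.1% of E at 4.0 d.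

    J + Z ⇌ E (K = 21.0 L mol⁻¹, k = 0.488 L mol⁻¹ min⁻¹)
    X + Z ⇌ Q (K = 660 L mol⁻¹, k = 7.00 L mol⁻¹ min⁻¹)
    X + L → D (k = 0.608 L mol⁻¹ min⁻¹)
    J ⇌ G (K = 0.750, k = 0.0133 min⁻¹)

Over the second half of the time, no species that holds the J in this flask moves by more than 0.2 percentage points. Put into the plateau number, this flask's result reads 12.0 L mol⁻¹. Carried to the neighbour flask with 140 mM of Z, that value gives 58.9% of E, and that neighbour holds 58.6%.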